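The numbers are those of an exercise; what happens was integrated by code.

Over 15 d in one closed, stirred flask at constant temperature, you want to know where each mole of substrate ends up.

    substrate ⇌ intermediate A (K1 = 0.110, k1 = 8.28 × 10⁻⁴ min⁻¹)
    substrate → intermediate B (k2 = 0.00167 min⁻¹)
    substrate → target (k3 = 0.0141 min⁻¹)
    intermediate B ⇌ intermediate C (K4 = 22.7, k4 = 0.00202 min⁻¹)
    2 substrate → self-condensation product (k5 = 6.40 × 10⁻⁴ M⁻¹ min⁻¹)
    target ⇌ isomer of the product (K6 = 0.970, k6 = 5.31 × 10⁻⁴ min⁻¹)
    solid reagent ⇌ partner, rate k7*(cs7 - [partner]) while solid is left; crystals form when [partner] > cs7 (cs7 = 0.29 M, k7 = 0.00107 min⁻¹)

substrate 0.40 M; solid reagent 1.50 equiv; time 15 d

- percentages count the substrate that a species holds: one self-condensation product counts as two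
- a step written with two of one species runs at k times the square of its concentration and takes two of it each time
- solid, in amounts per volume of the solution: solid reagent
- at the start none of the solid reagent is in solution
- the reaction counts as stopped when no species that holds the substrate changes by six tenths of a point or more over the second half of the time
- run time (flask): 15 d

* the state of affairs at 15 d: stopped, and by what, or still going (for what has run out or reacted, a solid counts together with what of it has only dissolved) (forward and back rates have come level / all of the substrate has reacted / it is still moving / the partner has run out first)
* how much of the substrate has reacted by 15 d
* how much target there is at 15 d, in percent of the substrate charged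
* how much isomer of the product there is at 15 d, in percent of the substrate charged
* how much intermediate C there is at 15 d, in percent of the substrate charged

Keep a ledger for the substrate. Step 3 has a half-life of 0.82 h by itself, shorter than the 0.29 d of step 2 and short against 15 d, so I expect the flask to end with the substrate reacted. The solid reagent and the partner stand in no step with the substrate, so they get no entry. Intermediate A is a loan rather than an entry: the forward half-life of step 1 is 0.58 d, slower than step 3, and at balance it holds 0.110 times the substrate, so it falls as the substrate falls.

The first entry depends on the charge: two substrate meet in step 5. Its rate follows a falling curve, so replace the curve by its mean. Averaged over the moles as they leave, a first-order decay stands at half the charge. Step 5 then removes substrate at twice k5 times that mean, against k2 plus k3. I call 1.62% the pairing share, the part of the charge lost to self-condensation. The error is small: at the start, pairing adds 3.24% to the decay rate, and integrating the curve so bent gives 1.59%.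

The rest divides by the selectivity factor 8.4: 88.0% goes to the target side and 10.4% to the side of intermediates B and C, and the books close at >99.9%. The forward half-lives of step 6, 0.91 d, and step 4, 5.72 h, are short against 15 d, so each side should reach its balance. That gives target 44.6%, isomer of the product 43.3% and intermediate C 9.98%.

The forecast, holding that “both reversible pairs fully equilibrate”, gave this end state: all of the substrate has reacted, with 100% conversion, 44.7% target, 43.4% isomer of the product and 10% intermediate C, three yields that differ from mine in the last place.

The simulation gives this end state: all of the substrate has reacted, with conversion 100%, target 44.7%, isomer of the product 43.3% and intermediate C 9.99%. In this flask steps 2, 3 and 5 ran while substrate was there; by 1.50 d the substrate stood at 0% and self-condensation product at 1.54%, against the pairing share of 1.62%. Step 6 ran on after that, taking target from 49.3% to 44.7% at 7.50 d. In the neighbouring flask with 0.10 M of substrate, the pairing share comes to 0.406%, and its self-condensation product stands at 0.390%.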